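**Remark on the chemistry (assumption):** both enantiomers of sparteine are taken to be purchasable, and the benzoate-directed deprotonation is taken to follow its usual sense, the (−)-diamine removing the pro-S proton.

## Analysis of the target

Target 24 is a trans-3,4-dibenzyl-γ-butyrolactone with a single five-membered ring (O1, carbonyl C2, C3, C4, C5) beside the two arenes. C3 carries C7' and ring B (3-hydroxy-4,5-dimethoxyphenyl), and C4 carries C7 and ring A (3,4-dimethoxyphenyl). Both stereocentres are R, and the two arylmethyl groups lie on opposite faces of the lactone. C3 is α to the carbonyl and can be epimerised, the trans arrangement being the more stable one, whereas C4 has no activating neighbour and must be set kinetically and then kept. The sensitive points are the one free phenol among four methyl ethers (carried here as a benzyl ether), the two electron-rich rings (open to electrophilic halogenation, oxidation and ring metallation) and the lactone. The difficulty is the near-symmetry of the skeleton: two arylmethyl arms that differ only in arene oxygenation sit on adjacent CH centres, so they must be introduced separately and both centres controlled absolutely. The strategy rests on one observation: with O1–C2 opened, C4 (with C7 and ring A) and C3 (with C7' and ring B) are each the carbinol carbon of a 2-arylethanol, capped by the one-carbon units C5 and C2. Each centre can therefore be generated as an α-oxygenated carbanion of an arylethanol ester, and the bonds C4–C5, C3–C4 and C2–C3 can all be made by migration of a carbon group from boron to carbon.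

## Retrosynthetic reasoning

**O1–C2 and the two benzyl ethers (24 ⇒ 23 ⇒ 22).** The lactone is opened to γ-hydroxy acid 23, which closes again under acid alone. The C5 hydroxyl and the ring B phenol of 23 are both masked as benzyl ethers in 22, so one hydrogenolysis frees both. The forward step must cleave two O–benzyl bonds and leave the two aryl–CH2–C bonds alone.

**C2–C3 (22 ⇒ 20 ⇒ 18).** The carboxyl carbon is taken off C3 and replaced by boron. A C–B bond is configurationally stable and not enolisable, and it can be exchanged for carbon with retention by inserting a one-carbon carbenoid. Oxidation of the resulting α-chloro boronic ester 20 then gives acid 22 directly. Cutting here rather than at C3–C7' keeps ring B on its benzylic carbon and leaves C3 as a boron-bearing stereocentre in 18, which is what a boronic ester homologation delivers.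

**C3–C4 (18 ⇒ 15 + 9).** C3 with its arm C7'–ring B is recognised as the oxygen-bearing carbon of arylethyl benzoate 9. The forward reaction is α-lithiation of 9 under a chiral diamine, capture by the boron of 15, and shift of C4 from boron to C3 with loss of the benzoate. The cut is made between the two stereocentres because each half then carries exactly one of them, and the centre on the migrating carbon passes through unchanged. The forward step must choose one of two enantiotopic protons of 9 and must rearrange faster than the boronate loses the C5 alkoxy group.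

**C4–C5 (15 ⇒ 12 + 3).** The same operation one stage earlier: C4 with C7–ring A comes from benzoate 3, and C5 arrives as the benzyloxymethyl group of boronic ester 12, which migrates onto C4. Bringing C5 in on boron and already oxygenated means the lactone oxygen O1 needs no later oxidation, and the two homologations can be run back to back.

**Building blocks (12 ⇒ 10; 3 ⇒ 1 + 2; 9 ⇒ 8 + 2; 8 ⇒ 6 ⇒ 5 ⇒ 4).** 12 comes from bromomethyl boronic ester 10 by alkoxide substitution through boron. The hindered benzoates 3 and 9 come from alcohols 1 and 8 and acid 2 by Mitsunobu esterification. Alcohol 8 is reached from aldehyde 4 by benzylation (5), methylenation (6) and anti-Markovnikov hydration through trialkylborane 7.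

## Alternatives that were turned down

**Alternative 1: C4 as a latent symmetric centre.**
- Disconnection: the ring A aryl–C7 bond and O1–C2. C4 is traced back to a carbon bearing two equal hydroxymethyl arms, held as an acetonide in (2R)-3-[3-(benzyloxy)-4,5-dimethoxyphenyl]-2-(2,2-dimethyl-1,3-dioxan-5-yl)propanoic acid A2.
- Key step: aqueous acid removes the acetonide and the carboxyl group lactonises reversibly onto either arm. The equilibrium should settle on the trans lactone (3R,4S)-3-[3-(benzyloxy)-4,5-dimethoxybenzyl]-4-(hydroxymethyl)dihydrofuran-2(3H)-one A1, which fixes C4.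
- For: only C3 needs a chiral controller, and C4 is set by thermodynamics with cheap reagents. On economy of chiral material it is stronger than the chosen route.
- Against: the trans preference depends on the steric demand of a hydroxymethyl group, which is small, so the bias may be modest. Translactonisation also stays open whenever the free hydroxyl and the lactone coexist. Ring A must then be attached to the hydroxymethyl carbon of A1 by activation and an sp3–sp2 coupling, next to a lactone that reacts with aryl-metal reagents and has an epimerisable α-centre.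
- Comparison: the aryl group enters late and linearly, and the step count is no lower. The chosen route brings both arms in with their benzylic carbons attached and sets both centres kinetically by reagent.

**Alternative 2: tethered union of C3 and C4 by reductive enyne cyclisation.**
- Disconnection: C3–C4 and the C–H bonds at C7 and C7', leading to the ester (E)-3-(3,4-dimethoxyphenyl)prop-2-en-1-yl 3-[3-(benzyloxy)-4,5-dimethoxyphenyl]prop-2-ynoate A4.
- Key step: a cationic monovalent rhodium complex such as [Rh(cod)2]OTf with a chiral bisphosphine couples alkyne and alkene oxidatively to a rhodacyclopentene, forming C3–C4 and the ring. Hydrogen then cleaves both Rh–C bonds to give (R,Z)-3-[3-(benzyloxy)-4,5-dimethoxybenzylidene]-4-(3,4-dimethoxybenzyl)dihydrofuran-2(3H)-one A3.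
- For: A4 is an ester of two simple halves, and ring, C3–C4 bond and C4 configuration arise in one catalytic step. On step count and catalytic use of chirality it is clearly stronger.
- Against: an ester tether prefers the conformation that holds the two π-systems apart. The alkene is 1,2-disubstituted and aryl-conjugated, so it inserts slowly. Cationic rhodium under hydrogen can simply reduce the alkynoate or the alkene, the allylic ester can ionise, and β-hydride elimination from the rhodacycle leads to a diene.
- C3 is not set by the key step. Hydrogenating the exocyclic C3=C7' bond of A3 adds hydrogen anti to the C4 arm, which gives the cis relationship, so a base equilibration at C3 would have to follow.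
- Comparison: the chosen route is longer and stoichiometric in the chiral diamine. In return, each centre is fixed by a separate, well-understood event that does not depend on chemoselectivity at a metal.

**Alternative 3: cathodic carboxylation of a styrene.**
- Disconnection: C2–C3 and O1–C2, leading to (2R,3E)-4-[3-(benzyloxy)-4,5-dimethoxyphenyl]-2-(3,4-dimethoxybenzyl)but-3-en-1-ol A6, in which C4 is already set.
- Key step: reduction at the cathode under carbon dioxide. C3 of the reduced styrene attacks carbon dioxide, C7' is protonated, and acidic work-up closes the lactone to (3R,4R)-3-[3-(benzyloxy)-4,5-dimethoxybenzyl]-4-(3,4-dimethoxybenzyl)dihydrofuran-2(3H)-one A5.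
- For: C2 comes from carbon dioxide, no boron or tin is used, the lactone closes by itself, and a wrong C3 epimer could be corrected by base because trans is favoured. In reagent cost it is stronger.
- Against: C3 is formed by an open-chain carbanion next to C4, where 1,2-induction is weak. Dicarboxylation at C7', plain reduction of the alkene and carbonate formation at the free hydroxyl all compete. The trioxygenated styrene is reduced only at very negative potential, close to where aryl benzyl ethers and carbon dioxide itself are reduced. A6 also needs its own enantioselective synthesis of C4.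
- Comparison: the length would be similar. The chosen route sets C3 and C4 by the same reagent-controlled event and does not depend on a narrow potential window.

Key step: step 7

## Route

**Step 1**
Reactants: 1 2-(3,4-dimethoxyphenyl)ethanol; 2 2,4,6-triisopropylbenzoic acid
Product: 3 2-(3,4-dimethoxyphenyl)ethyl 2,4,6-triisopropylbenzoate
Conditions: PPh3, DIAD, THF, 0 °C → rt
Reagents that add atoms: none
Why: Mitsunobu esterification: the primary alcohol is activated as its alkoxyphosphonium ion and displaced by the hindered carboxylate, so the acid chloride of a doubly ortho-substituted acid is not needed; no stereocentre is involved.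

**Step 2**
Reactants: 4 3-hydroxy-4,5-dimethoxybenzaldehyde
Product: 5 3-(benzyloxy)-4,5-dimethoxybenzaldehyde
Conditions: BnBr, K2CO3, DMF, rt
Reagents that add atoms: benzyl bromide, BrCc1ccccc1
Why: Williamson ether synthesis on the phenoxide; the aldehyde has no α-hydrogen and is inert to K2CO3, and benzyl is chosen because it leaves in the last step together with the C5 benzyl ether.

**Step 3**
Reactants: 5 3-(benzyloxy)-4,5-dimethoxybenzaldehyde
Product: 6 1-(benzyloxy)-5-ethenyl-2,3-dimethoxybenzene
Conditions: Ph3PCH3Br, KOt-Bu, THF, 0 °C → rt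
Reagents that add atoms: methyltriphenylphosphonium bromide, [Br-].C[P+](c1ccccc1)(c1ccccc1)c1ccccc1
Why: Wittig methylenation with the non-stabilised ylide; a non-enolisable aryl aldehyde should react cleanly and the benzyl ether is untouched.

**Step 4**
Reactants: 6 1-(benzyloxy)-5-ethenyl-2,3-dimethoxybenzene
Product: 8 2-[3-(benzyloxy)-4,5-dimethoxyphenyl]ethanol, via B-alkyl borabicyclononane 7 (not isolated)
Conditions: 9-BBN, THF, 0 °C → rt; then aq. NaOH, H2O2, 0 °C → rt
Reagents that add atoms: hydrogen peroxide, OO; 9-borabicyclo[3.3.1]nonane, B1C2CCCC1CCC2 (its atoms are held only in 7)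
Why: Hydroboration–oxidation: the bulky borane places boron on the terminal carbon of the styrene, and alkaline peroxide replaces C–B by C–O with retention, giving the primary 2-arylethanol.

**Step 5**
Reactants: 8 2-[3-(benzyloxy)-4,5-dimethoxyphenyl]ethanol; 2 2,4,6-triisopropylbenzoic acid
Product: 9 2-[3-(benzyloxy)-4,5-dimethoxyphenyl]ethyl 2,4,6-triisopropylbenzoate
Conditions: PPh3, DIAD, THF, 0 °C → rt
Reagents that add atoms: none
Why: Mitsunobu esterification as in step 1; the aryl benzyl ether and the methyl ethers are inert.

**Step 6**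
Reactants: 10 2-(bromomethyl)-4,4,5,5-tetramethyl-1,3,2-dioxaborolane
Product: 12 2-[(benzyloxy)methyl]-4,4,5,5-tetramethyl-1,3,2-dioxaborolane, via sodium boronate complex 11 (not isolated)
Conditions: BnOH, NaH, THF, 0 °C; then 10, THF/DMSO, 0 °C → 50 °C
Reagents that add atoms: benzyl alcohol, OCc1ccccc1; sodium hydride, [Na+].[H-] (its sodium is held only in 11)
Why: Matteson-type substitution of an α-halo boronic ester: the alkoxide adds to boron to give 11 and the benzyloxy group then shifts from boron to carbon with loss of bromide, so no direct displacement at the hindered carbon is required.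

**Step 7**
Reactants: 3 2-(3,4-dimethoxyphenyl)ethyl 2,4,6-triisopropylbenzoate; 12 2-[(benzyloxy)methyl]-4,4,5,5-tetramethyl-1,3,2-dioxaborolane; 9 2-[3-(benzyloxy)-4,5-dimethoxyphenyl]ethyl 2,4,6-triisopropylbenzoate
Product: 18 2-[(2R,3R)-3-[(benzyloxy)methyl]-1-[3-(benzyloxy)-4,5-dimethoxyphenyl]-4-(3,4-dimethoxyphenyl)butan-2-yl]-4,4,5,5-tetramethyl-1,3,2-dioxaborolane, via lithiated ring A benzoate 13 (not isolated), via first lithium boronate complex 14 (not isolated), via ring A secondary boronic ester 15 (not isolated), via lithiated ring B benzoate 16 (not isolated), via second lithium boronate complex 17 (not isolated)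
Conditions: (a) 3 (slight excess over base), (+)-sparteine, s-BuLi, Et2O, −78 °C, 5 h; then 12, −78 °C → 35 °C; filtration through a silica plug, no chromatography; (b) 9 (slight excess over base), (−)-sparteine, s-BuLi, Et2O, −78 °C, 5 h; then crude 15, −78 °C → 35 °C
Reagents that add atoms: sec-butyllithium, [Li]C(C)CC (its lithium is held only in 13, 14, 16 and 17; no atom of it remains in 18)
Why: This is reagent-controlled lithiation–borylation run twice, that is, diamine-mediated α-lithiation of an O-alkyl 2,4,6-triisopropylbenzoate joined to a Matteson-type 1,2-metallate rearrangement. In stage (a) s-BuLi·(+)-sparteine, pre-complexed to the carbonyl of 3, removes the pro-R proton of the OCH2 group to give the configurationally stable (R)-carbenoid 13, which adds to the boron of 12 with retention to give 14; on warming, the benzyloxymethyl group shifts from boron to carbon anti to the departing carboxylate (inversion at C4), forming C4–C5 and 15. In stage (b) s-BuLi·(−)-sparteine removes the pro-S proton of 9, carbenoid 16 captures 15 with retention to give 17, and C4 migrates with retention of its own configuration and inversion at C3, forming C3–C4. No ring is closed. C4 is thus controlled only by the hand of the diamine in the first lithiation and C3 only by that in the second, the centre on the migrating carbon playing no part; opposite hands give the relative configuration that becomes trans in the lactone, and because two independent selections are combined, the wrong combinations appear as separable diastereomers and not as the enantiomer. Lithiation α to oxygen, and not at the benzylic CH2, on the rings or at ArOCH2Ph, rests on the complex-induced proximity effect of the benzoate carbonyl and on s-BuLi being the limiting reagent, so that no free base meets 12 or 15. Single homologation in each stage is expected because surplus carbenoid decomposes below the temperature at which 14 and 17 rearrange. In 17, migration should outrun β-elimination across C4–C5 because the hindered carboxylate on C3 is a far better leaving group than the benzyloxide on C5.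

**Step 8**
Reactants: 18 2-[(2R,3R)-3-[(benzyloxy)methyl]-1-[3-(benzyloxy)-4,5-dimethoxyphenyl]-4-(3,4-dimethoxyphenyl)butan-2-yl]-4,4,5,5-tetramethyl-1,3,2-dioxaborolane
Product: 20 2-[(2R,3R)-3-[(benzyloxy)methyl]-2-[3-(benzyloxy)-4,5-dimethoxybenzyl]-1-chloro-4-(3,4-dimethoxyphenyl)butyl]-4,4,5,5-tetramethyl-1,3,2-dioxaborolane (both epimers at the chlorinated carbon), via dichloromethyl boronate complex 19 (not isolated)
Conditions: CH2Cl2, n-BuLi, THF, −100 °C; then 18, −100 °C → rt
Reagents that add atoms: dichloromethane, ClCCl; n-butyllithium, [Li]CCCC (its lithium is held only in 19)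
Why: Matteson homologation: LiCHCl2 adds to boron to give 19 and C3 migrates to the carbenoid carbon with loss of chloride and retention at C3; the new CHCl centre forms as a mixture, which does not matter because it becomes the carbonyl carbon C2.

**Step 9**
Reactants: 20 2-[(2R,3R)-3-[(benzyloxy)methyl]-2-[3-(benzyloxy)-4,5-dimethoxybenzyl]-1-chloro-4-(3,4-dimethoxyphenyl)butyl]-4,4,5,5-tetramethyl-1,3,2-dioxaborolane
Product: 22 (2R,3R)-4-(benzyloxy)-2-[3-(benzyloxy)-4,5-dimethoxybenzyl]-3-(3,4-dimethoxybenzyl)butanoic acid, via aldehyde 21 (not isolated)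
Conditions: NaClO2, NaH2PO4, 2-methyl-2-butene, t-BuOH/THF/H2O, 0 °C → rt
Reagents that add atoms: sodium chlorite, [Na+].[O-]Cl=O
Why: Chlorite oxidation of an α-chloro boronic ester: nucleophilic chlorite replaces C–B by C–O, the α-chloro alkoxide collapses to aldehyde 21, and 21 is oxidised at once under the same buffered Pinnick conditions, so the enolisable centre C3 spends little time at the aldehyde stage. The alkene scavenger traps hypochlorite and protects the electron-rich rings.

**Step 10**
Reactants: 22 (2R,3R)-4-(benzyloxy)-2-[3-(benzyloxy)-4,5-dimethoxybenzyl]-3-(3,4-dimethoxybenzyl)butanoic acid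
Product: 24 (3R,4R)-4-(3,4-dimethoxybenzyl)-3-(3-hydroxy-4,5-dimethoxybenzyl)dihydrofuran-2(3H)-one, via hydroxy acid 23 (not isolated)
Conditions: H2 (1 atm), 10% Pd/C, EtOAc/EtOH, rt; then p-TsOH·H2O (cat.), CH2Cl2, rt
Reagents that add atoms: none
Why: Hydrogenolysis over palladium on carbon cleaves the aryl and the alkyl benzyl ether, while the two aryl–CH2–C bonds, which carry no heteroatom, stay; γ-hydroxy acid 23 then closes to the five-membered lactone under acid catalysis. Neither stereocentre is touched, and trans is also the preferred arrangement at the enolisable C3.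

## Compound list

1 | 2-(3,4-dimethoxyphenyl)ethanol | COc1ccc(CCO)cc1OC | starting material
2 | 2,4,6-triisopropylbenzoic acid | CC(C)c1cc(C(C)C)c(C(=O)O)c(C(C)C)c1 | starting material
3 | 2-(3,4-dimethoxyphenyl)ethyl 2,4,6-triisopropylbenzoate | COc1ccc(CCOC(=O)c2c(C(C)C)cc(C(C)C)cc2C(C)C)cc1OC | intermediate
4 | 3-hydroxy-4,5-dimethoxybenzaldehyde | COc1cc(C=O)cc(O)c1OC | starting material
5 | 3-(benzyloxy)-4,5-dimethoxybenzaldehyde | COc1cc(C=O)cc(OCc2ccccc2)c1OC | intermediate
6 | 1-(benzyloxy)-5-ethenyl-2,3-dimethoxybenzene | COc1cc(C=C)cc(OCc2ccccc2)c1OC | intermediate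
7 | 9-{2-[3-(benzyloxy)-4,5-dimethoxyphenyl]ethyl}-9-borabicyclo[3.3.1]nonane (not isolated) | COc1cc(CCB2C3CCCC2CCC3)cc(OCc2ccccc2)c1OC | intermediate
8 | 2-[3-(benzyloxy)-4,5-dimethoxyphenyl]ethanol | COc1cc(CCO)cc(OCc2ccccc2)c1OC | intermediate
9 | 2-[3-(benzyloxy)-4,5-dimethoxyphenyl]ethyl 2,4,6-triisopropylbenzoate | COc1cc(CCOC(=O)c2c(C(C)C)cc(C(C)C)cc2C(C)C)cc(OCc2ccccc2)c1OC | intermediate
10 | 2-(bromomethyl)-4,4,5,5-tetramethyl-1,3,2-dioxaborolane | CC1(C)OB(CBr)OC1(C)C | starting material
11 | sodium 2-(benzyloxy)-2-(bromomethyl)-4,4,5,5-tetramethyl-1,3,2-dioxaborolan-2-uide (not isolated) | [Na+].CC1(C)O[B-](CBr)(OCc2ccccc2)OC1(C)C | intermediate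
12 | 2-[(benzyloxy)methyl]-4,4,5,5-tetramethyl-1,3,2-dioxaborolane | CC1(C)OB(COCc2ccccc2)OC1(C)C | intermediate
13 | (1R)-2-(3,4-dimethoxyphenyl)-1-lithioethyl 2,4,6-triisopropylbenzoate, as its (+)-sparteine complex (not isolated) | COc1ccc(C[C@@H]([Li])OC(=O)c2c(C(C)C)cc(C(C)C)cc2C(C)C)cc1OC | intermediate
14 | lithium 2-[(benzyloxy)methyl]-2-[(1R)-2-(3,4-dimethoxyphenyl)-1-(2,4,6-triisopropylbenzoyloxy)ethyl]-4,4,5,5-tetramethyl-1,3,2-dioxaborolan-2-uide (not isolated) | [Li+].COc1ccc(C[C@@H]([B-]2(COCc3ccccc3)OC(C)(C)C(C)(C)O2)OC(=O)c2c(C(C)C)cc(C(C)C)cc2C(C)C)cc1OC | intermediate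
15 | 2-[(2S)-1-(benzyloxy)-3-(3,4-dimethoxyphenyl)propan-2-yl]-4,4,5,5-tetramethyl-1,3,2-dioxaborolane (not isolated) | COc1ccc(C[C@@H](COCc2ccccc2)B2OC(C)(C)C(C)(C)O2)cc1OC | intermediate
16 | (1S)-2-[3-(benzyloxy)-4,5-dimethoxyphenyl]-1-lithioethyl 2,4,6-triisopropylbenzoate, as its (−)-sparteine complex (not isolated) | COc1cc(C[C@H]([Li])OC(=O)c2c(C(C)C)cc(C(C)C)cc2C(C)C)cc(OCc2ccccc2)c1OC | intermediate
17 | lithium 2-[(1S)-2-[3-(benzyloxy)-4,5-dimethoxyphenyl]-1-(2,4,6-triisopropylbenzoyloxy)ethyl]-2-[(2S)-1-(benzyloxy)-3-(3,4-dimethoxyphenyl)propan-2-yl]-4,4,5,5-tetramethyl-1,3,2-dioxaborolan-2-uide (not isolated) | [Li+].COc1cc(C[C@H]([B-]2([C@@H](Cc3ccc(OC)c(OC)c3)COCc3ccccc3)OC(C)(C)C(C)(C)O2)OC(=O)c2c(C(C)C)cc(C(C)C)cc2C(C)C)cc(OCc2ccccc2)c1OC | intermediate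
18 | 2-[(2R,3R)-3-[(benzyloxy)methyl]-1-[3-(benzyloxy)-4,5-dimethoxyphenyl]-4-(3,4-dimethoxyphenyl)butan-2-yl]-4,4,5,5-tetramethyl-1,3,2-dioxaborolane | COc1ccc(C[C@H]([C@H](B2OC(C)(C)C(C)(C)O2)Cc2cc(OCc3ccccc3)c(OC)c(OC)c2)COCc2ccccc2)cc1OC | intermediate
19 | lithium 2-[(2R,3R)-3-[(benzyloxy)methyl]-1-[3-(benzyloxy)-4,5-dimethoxyphenyl]-4-(3,4-dimethoxyphenyl)butan-2-yl]-2-(dichloromethyl)-4,4,5,5-tetramethyl-1,3,2-dioxaborolan-2-uide (not isolated) | [Li+].COc1ccc(C[C@H]([C@H]([B-]2(C(Cl)Cl)OC(C)(C)C(C)(C)O2)Cc2cc(OCc3ccccc3)c(OC)c(OC)c2)COCc2ccccc2)cc1OC | intermediate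
20 | 2-[(2R,3R)-3-[(benzyloxy)methyl]-2-[3-(benzyloxy)-4,5-dimethoxybenzyl]-1-chloro-4-(3,4-dimethoxyphenyl)butyl]-4,4,5,5-tetramethyl-1,3,2-dioxaborolane (both epimers at C1) | COc1ccc(C[C@H]([C@H](C(Cl)B2OC(C)(C)C(C)(C)O2)Cc2cc(OCc3ccccc3)c(OC)c(OC)c2)COCc2ccccc2)cc1OC | intermediate
21 | (2R,3R)-4-(benzyloxy)-2-[3-(benzyloxy)-4,5-dimethoxybenzyl]-3-(3,4-dimethoxybenzyl)butanal (not isolated) | COc1ccc(C[C@H]([C@H](C=O)Cc2cc(OCc3ccccc3)c(OC)c(OC)c2)COCc2ccccc2)cc1OC | intermediate
22 | (2R,3R)-4-(benzyloxy)-2-[3-(benzyloxy)-4,5-dimethoxybenzyl]-3-(3,4-dimethoxybenzyl)butanoic acid | COc1ccc(C[C@H]([C@H](C(=O)O)Cc2cc(OCc3ccccc3)c(OC)c(OC)c2)COCc2ccccc2)cc1OC | intermediate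
23 | (2R,3R)-4-hydroxy-2-(3-hydroxy-4,5-dimethoxybenzyl)-3-(3,4-dimethoxybenzyl)butanoic acid (not isolated) | COc1ccc(C[C@H]([C@H](C(=O)O)Cc2cc(O)c(OC)c(OC)c2)CO)cc1OC | intermediate
24 | (3R,4R)-4-(3,4-dimethoxybenzyl)-3-(3-hydroxy-4,5-dimethoxybenzyl)dihydrofuran-2(3H)-one | COc1ccc(C[C@H]2COC(=O)[C@@H]2Cc2cc(O)c(OC)c(OC)c2)cc1OC | target

## Step count and least certain steps

Total: 10 steps. Longest linear sequence: 8 steps (4 → 5 → 6 → 8 → 9 → 18 → 20 → 22 → 24); 3 and 12 are each one step from purchased material.

**Step 7 (key step).**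
- What may go wrong: loss of material and of stereochemical purity because the two stages are telescoped. During the long exposure of 3 and 9 to the s-BuLi/diamine base, deprotonation at the benzylic CH2 (followed by loss of carboxylate) or at ArOCH2Ph can compete. Residual base can add to the boron of 12 or 15, surplus 13 can homologate 15 a second time, and the diamine of the first hand enters the second lithiation. None of these by-products is removed between the stages.
- Fallback: make the carbenoids by tin–lithium exchange from isolated stannanes, setting out from 3 and 9 and coming back at 18.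
  - 3 is lithiated as in stage (a) and quenched with Me3SnCl to give (R)-2-(3,4-dimethoxyphenyl)-1-(trimethylstannyl)ethyl 2,4,6-triisopropylbenzoate F1, which is purified and, if crystalline, enriched.
  - 9 gives with (−)-sparteine in the same way (S)-2-[3-(benzyloxy)-4,5-dimethoxyphenyl]-1-(trimethylstannyl)ethyl 2,4,6-triisopropylbenzoate F2.
  - n-BuLi (Et2O, −78 °C) converts F1 into diamine-free 13 within minutes; 12 is added and 15 is isolated by chromatography.
  - F2 is treated likewise, 15 is added, and warming gives 18.
  - The chiral reagents are then of checked purity, exactly one equivalent of carbenoid is used, and no strong base or diamine is present when boron is engaged.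

**Step 8.**
- What may go wrong: slow capture of the short-lived LiCHCl2 by the hindered, doubly β-branched secondary boronic ester, so that the carbenoid decomposes and 18 is returned.
- Fallback: set out from 18 and come back at 21. Vinyllithium is added to boron, followed by I2 and NaOMe (Zweifel olefination, retention at C3), to give 1-(benzyloxy)-5-{(2S,3R)-3-[(benzyloxy)methyl]-4-(3,4-dimethoxyphenyl)-2-ethenylbutyl}-2,3-dimethoxybenzene F3. Cleavage of the terminal alkene with OsO4 (cat.), NaIO4 and 2,6-lutidine in dioxane/H2O gives 21, which is oxidised to 22 under the Pinnick conditions of step 9. The vinyl nucleophile is stable, small and can be used in excess.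

**Step 9.**
- What may go wrong: electrophilic chlorination of the two electron-rich rings by hypochlorite or ClO2 if scavenging is incomplete, and epimerisation at C3 if the aldehyde accumulates.
- Fallback: set out from 18 and come back at 22 without a chlorine oxidant. LiCH2Cl (from BrCH2Cl and n-BuLi, THF, −78 °C) inserts a methylene to give 2-{(2R,3R)-3-[(benzyloxy)methyl]-2-[3-(benzyloxy)-4,5-dimethoxybenzyl]-4-(3,4-dimethoxyphenyl)butyl}-4,4,5,5-tetramethyl-1,3,2-dioxaborolane F4. NaBO3·4H2O in THF/H2O gives (2R,3R)-4-(benzyloxy)-2-[3-(benzyloxy)-4,5-dimethoxybenzyl]-3-(3,4-dimethoxybenzyl)butan-1-ol F5. PhI(OAc)2 with catalytic TEMPO in MeCN/H2O oxidises the primary alcohol to 22.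

**Step 10.**
- What may go wrong: partial epimerisation at C3, carried over from the aldehyde stage or arising during acid-catalysed closure, so that the product contains the cis lactone.
- Fallback: set out from 22 and come back at 24 under thermodynamic control of C3. Hydrogenolysis and closure are run as before, and the mixture of 24 and (3S,4R)-4-(3,4-dimethoxybenzyl)-3-(3-hydroxy-4,5-dimethoxybenzyl)dihydrofuran-2(3H)-one F6 is equilibrated with DBU in toluene. C4 is fixed and trans is favoured, so the mixture should converge on 24.

## Further compounds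

F1 | step 7 | (R)-2-(3,4-dimethoxyphenyl)-1-(trimethylstannyl)ethyl 2,4,6-triisopropylbenzoate | COc1ccc(C[C@@H]([Sn](C)(C)C)OC(=O)c2c(C(C)C)cc(C(C)C)cc2C(C)C)cc1OC
F2 | step 7 | (S)-2-[3-(benzyloxy)-4,5-dimethoxyphenyl]-1-(trimethylstannyl)ethyl 2,4,6-triisopropylbenzoate | COc1cc(C[C@H]([Sn](C)(C)C)OC(=O)c2c(C(C)C)cc(C(C)C)cc2C(C)C)cc(OCc2ccccc2)c1OC
F3 | step 8 | 1-(benzyloxy)-5-{(2S,3R)-3-[(benzyloxy)methyl]-4-(3,4-dimethoxyphenyl)-2-ethenylbutyl}-2,3-dimethoxybenzene | COc1ccc(C[C@H]([C@H](C=C)Cc2cc(OCc3ccccc3)c(OC)c(OC)c2)COCc2ccccc2)cc1OC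
F4 | step 9 | 2-{(2R,3R)-3-[(benzyloxy)methyl]-2-[3-(benzyloxy)-4,5-dimethoxybenzyl]-4-(3,4-dimethoxyphenyl)butyl}-4,4,5,5-tetramethyl-1,3,2-dioxaborolane | COc1ccc(C[C@H]([C@H](CB2OC(C)(C)C(C)(C)O2)Cc2cc(OCc3ccccc3)c(OC)c(OC)c2)COCc2ccccc2)cc1OC
F5 | step 9 | (2R,3R)-4-(benzyloxy)-2-[3-(benzyloxy)-4,5-dimethoxybenzyl]-3-(3,4-dimethoxybenzyl)butan-1-ol | COc1ccc(C[C@H]([C@H](CO)Cc2cc(OCc3ccccc3)c(OC)c(OC)c2)COCc2ccccc2)cc1OC
F6 | step 10 | (3S,4R)-4-(3,4-dimethoxybenzyl)-3-(3-hydroxy-4,5-dimethoxybenzyl)dihydrofuran-2(3H)-one | COc1ccc(C[C@H]2COC(=O)[C@H]2Cc2cc(O)c(OC)c(OC)c2)cc1OC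
A1 | alternative 1 | (3R,4S)-3-[3-(benzyloxy)-4,5-dimethoxybenzyl]-4-(hydroxymethyl)dihydrofuran-2(3H)-one | OC[C@H]1COC(=O)[C@@H]1Cc1cc(OCc2ccccc2)c(OC)c(OC)c1
A2 | alternative 1 | (2R)-3-[3-(benzyloxy)-4,5-dimethoxyphenyl]-2-(2,2-dimethyl-1,3-dioxan-5-yl)propanoic acid | OC(=O)[C@@H](C1COC(C)(C)OC1)Cc1cc(OCc2ccccc2)c(OC)c(OC)c1
A3 | alternative 2 | (R,Z)-3-[3-(benzyloxy)-4,5-dimethoxybenzylidene]-4-(3,4-dimethoxybenzyl)dihydrofuran-2(3H)-one | COc1ccc(C[C@H]2COC(=O)/C2=C\c2cc(OCc3ccccc3)c(OC)c(OC)c2)cc1OC
A4 | alternative 2 | (E)-3-(3,4-dimethoxyphenyl)prop-2-en-1-yl 3-[3-(benzyloxy)-4,5-dimethoxyphenyl]prop-2-ynoate | COc1ccc(/C=C/COC(=O)C#Cc2cc(OCc3ccccc3)c(OC)c(OC)c2)cc1OC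
A5 | alternative 3 | (3R,4R)-3-[3-(benzyloxy)-4,5-dimethoxybenzyl]-4-(3,4-dimethoxybenzyl)dihydrofuran-2(3H)-one | COc1ccc(C[C@H]2COC(=O)[C@@H]2Cc2cc(OCc3ccccc3)c(OC)c(OC)c2)cc1OC
A6 | alternative 3 | (2R,3E)-4-[3-(benzyloxy)-4,5-dimethoxyphenyl]-2-(3,4-dimethoxybenzyl)but-3-en-1-ol | COc1ccc(C[C@H](/C=C/c2cc(OCc3ccccc3)c(OC)c(OC)c2)CO)cc1OC
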